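**Strategy.** Sequoiaflavone is cut at the C4–C4a bond of the apigenin unit that carries the biaryl bond at C8 (unit 2). A (Z)-β-aryloxycinnamic acid, whose ether oxygen (the future O1) sits on a 3,5-dibenzyloxyphenyl ring with ring B of unit 1 already on one ortho carbon, undergoes intramolecular Friedel–Crafts acylation at the only free ortho carbon. One operation thus closes ring C of unit 2 and fixes the 8-aryl (not 6-aryl) pattern. The acid is released from an allyl ester under neutral palladium catalysis, because acidolysis of a tert-butyl ester would expose the cation-trapping trialkoxyarene to tert-butyl cations. The methyl benzoate handle then grows into the 7-methoxy flavone (unit 1) by Baker–Venkataraman chemistry.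

Key step: step 7

Assumption: any E enol ether formed in step 5 is carried forward with the Z isomer, since reversible protonation of the enol ether in the acidic medium of step 7 should interconvert the two.

**Step 1**
Reactants: 1 methyl 4-hydroxy-3-iodobenzoate
Product: 2 methyl 4-(benzyloxy)-3-iodobenzoate
Conditions: BnBr, K2CO3, DMF, 60 °C
Reagents that add atoms: benzyl bromide, BrCc1ccccc1
Why: Williamson ether synthesis in which the phenoxide displaces bromide from benzyl bromide while the methyl ester and the aryl iodide stay untouched.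

**Step 2**
Reactants: 2 methyl 4-(benzyloxy)-3-iodobenzoate
Product: 3 methyl 4-(benzyloxy)-3-(tributylstannyl)benzoate
Conditions: (Bu3Sn)2, Pd(PPh3)4 (cat.), toluene, 110 °C
Reagents that add atoms: hexabutylditin, CCCC[Sn](CCCC)(CCCC)[Sn](CCCC)(CCCC)CCCC
Why: Palladium-catalysed stannylation of an aryl iodide with a distannane (oxidative addition to zerovalent palladium, tin–tin transmetalation, reductive elimination), which tolerates the ester and the benzyl ether.

**Step 3**
Reactants: 3 methyl 4-(benzyloxy)-3-(tributylstannyl)benzoate; 4 3,5-bis(benzyloxy)phenol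
Product: 6 methyl 4-(benzyloxy)-3-[2,4-bis(benzyloxy)-6-hydroxyphenyl]benzoate, via aryllead triacetate 5 (not isolated)
Conditions: Pb(OAc)4, Hg(OAc)2 (cat.), CHCl3, 40 °C; then 4 (excess), pyridine, 60 °C
Reagents that add atoms: none
Why: Pinhey arylation, in which mercury-catalysed tin–lead exchange gives the aryllead triacetate, the phenoxide of 4 binds to tetravalent lead and ligand coupling delivers the aryl group to an ortho carbon only (the two ortho carbons of 4 are equivalent), an excess of 4 limiting a second arylation.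

**Step 4**
Reactants: 7 1-(benzyloxy)-4-ethynylbenzene
Product: 9 allyl 3-[4-(benzyloxy)phenyl]prop-2-ynoate, via lithium acetylide 8 (not isolated)
Conditions: n-BuLi, THF, −78 °C; then ClCO2CH2CH=CH2, −78 to 0 °C
Reagents that add atoms: allyl chloroformate, C=CCOC(Cl)=O
Why: Deprotonation of the terminal alkyne and C-acylation of the lithium acetylide by a chloroformate is a standard alkynoate synthesis, and the low temperature leaves the benzylic ether protons alone.

**Step 5**
Reactants: 6 methyl 4-(benzyloxy)-3-[2,4-bis(benzyloxy)-6-hydroxyphenyl]benzoate; 9 allyl 3-[4-(benzyloxy)phenyl]prop-2-ynoate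
Product: 10 allyl (Z)-3-{3,5-bis(benzyloxy)-2-[2-(benzyloxy)-5-(methoxycarbonyl)phenyl]phenoxy}-3-[4-(benzyloxy)phenyl]acrylate
Conditions: Cs2CO3 (0.3 equiv), DMF, 60 °C
Reagents that add atoms: none
Why: Base-catalysed oxa-Michael (Ruhemann-type) addition of the phenoxide to the β-carbon of the arylpropiolate, where anti protonation of the allenolate is expected to favour the Z enol ether and the catalytic carbonate leaves both esters intact.

**Step 6**
Reactants: 10 allyl (Z)-3-{3,5-bis(benzyloxy)-2-[2-(benzyloxy)-5-(methoxycarbonyl)phenyl]phenoxy}-3-[4-(benzyloxy)phenyl]acrylate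
Product: 11 (Z)-3-{3,5-bis(benzyloxy)-2-[2-(benzyloxy)-5-(methoxycarbonyl)phenyl]phenoxy}-3-[4-(benzyloxy)phenyl]acrylic acid
Conditions: Pd(PPh3)4 (cat.), PhSO2Na, THF/MeOH, rt; then cold dil. HCl wash
Reagents that add atoms: none
Why: Tsuji–Trost deallylation, in which zerovalent palladium ionises only the allyl ester and the soft, non-basic sulfinate traps the π-allyl complex as a sulfone, so the acid is freed without strong acid, hydroxide or an amine that could attack the enol ether or the methyl ester.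

**Step 7**
Reactants: 11 (Z)-3-{3,5-bis(benzyloxy)-2-[2-(benzyloxy)-5-(methoxycarbonyl)phenyl]phenoxy}-3-[4-(benzyloxy)phenyl]acrylic acid
Product: 13 methyl 4-(benzyloxy)-3-{5,7-bis(benzyloxy)-2-[4-(benzyloxy)phenyl]-4-oxochromen-8-yl}benzoate, via mixed trifluoroacetic anhydride 12 (not isolated)
Conditions: (CF3CO)2O (1.5 equiv), CH2Cl2, 0 °C to rt
Reagents that add atoms: none
Why: Trifluoroacetic anhydride converts the acrylic acid into the mixed anhydride 12, whose acyl carbon (as the anhydride or the derived acylium ion) is attacked by the phenoxy ring at its only unsubstituted ortho carbon, and loss of a proton from the arenium ion gives the pyranone. This is an intramolecular Friedel–Crafts acylation of a β-aryloxycinnamic acid, the ring-closing event of the Ruhemann flavone synthesis. Ring C of unit 2 closes as a six-membered ring by 6-exo-trig attack of the arene carbon on the acyl carbon, forming the C4–C4a bond. No stereocentre is created; the only geometric requirement is that the acyl group lie cis to the aryloxy oxygen, which the Z alkene provides, and an E isomer can reach this geometry through reversible protonation of the enol ether by the trifluoroacetic acid released. Regiochemistry is secured by the substrate, because the second ortho carbon of the ether ring already carries ring B of unit 1, so the carbonyl must bond to the future C4a and the biaryl bond ends at C8. Chemoselectivity follows from nucleophilicity, since the trioxygenated ring is far more electron-rich than the ester-bearing ring, the benzyl groups or the β-aryl ring, where closure would in addition require a five-membered indenone.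

**Step 8**
Reactants: 13 methyl 4-(benzyloxy)-3-{5,7-bis(benzyloxy)-2-[4-(benzyloxy)phenyl]-4-oxochromen-8-yl}benzoate
Product: 14 4-(benzyloxy)-3-{5,7-bis(benzyloxy)-2-[4-(benzyloxy)phenyl]-4-oxochromen-8-yl}benzoic acid
Conditions: LiOH, THF/H2O, 40 °C; then dil. HCl
Reagents that add atoms: lithium hydroxide, [Li+].[OH-]
Why: Saponification of an unhindered methyl benzoate under mild conditions, under which the electron-rich 5,7-dialkoxy pyranone should resist ring opening and the benzyl ethers are inert.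

**Step 9**
Reactants: 15 2',6'-dihydroxy-4'-methoxyacetophenone
Product: 16 2'-(benzyloxy)-6'-hydroxy-4'-methoxyacetophenone
Conditions: BnBr (1 equiv), K2CO3, acetone, reflux
Reagents that add atoms: benzyl bromide, BrCc1ccccc1
Why: Williamson mono-benzylation, which should stop after one alkylation because the remaining hydroxyl is locked in a hydrogen bond to the acetyl carbonyl and is much less nucleophilic.

**Step 10**
Reactants: 14 4-(benzyloxy)-3-{5,7-bis(benzyloxy)-2-[4-(benzyloxy)phenyl]-4-oxochromen-8-yl}benzoic acid; 16 2'-(benzyloxy)-6'-hydroxy-4'-methoxyacetophenone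
Product: 17 2-acetyl-3-(benzyloxy)-5-methoxyphenyl 4-(benzyloxy)-3-{5,7-bis(benzyloxy)-2-[4-(benzyloxy)phenyl]-4-oxochromen-8-yl}benzoate
Conditions: DCC, DMAP (cat.), CH2Cl2, rt
Reagents that add atoms: none
Why: Steglich esterification, in which the carbodiimide activates the acid and DMAP transfers the acyl group to the chelated phenol under neutral conditions.

**Step 11**
Reactants: 17 2-acetyl-3-(benzyloxy)-5-methoxyphenyl 4-(benzyloxy)-3-{5,7-bis(benzyloxy)-2-[4-(benzyloxy)phenyl]-4-oxochromen-8-yl}benzoate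
Product: 18 1-[2-(benzyloxy)-6-hydroxy-4-methoxyphenyl]-3-(4-(benzyloxy)-3-{5,7-bis(benzyloxy)-2-[4-(benzyloxy)phenyl]-4-oxochromen-8-yl}phenyl)propane-1,3-dione
Conditions: LiN(SiMe3)2, THF, −78 to 0 °C; then dil. HCl
Reagents that add atoms: none
Why: Baker–Venkataraman rearrangement, in which the methyl ketone enolate attacks the neighbouring aryl ester intramolecularly to give the 1,3-diketone, and a non-nucleophilic amide base avoids attack on the flavone already present.

**Step 12**
Reactants: 18 1-[2-(benzyloxy)-6-hydroxy-4-methoxyphenyl]-3-(4-(benzyloxy)-3-{5,7-bis(benzyloxy)-2-[4-(benzyloxy)phenyl]-4-oxochromen-8-yl}phenyl)propane-1,3-dione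
Product: 19 5-(benzyloxy)-2-(4-(benzyloxy)-3-{5,7-bis(benzyloxy)-2-[4-(benzyloxy)phenyl]-4-oxochromen-8-yl}phenyl)-7-methoxychromen-4-one
Conditions: H2SO4 (cat.), AcOH, 80 °C
Reagents that add atoms: none
Why: Acid-catalysed cyclodehydration of the ortho-hydroxyaryl 1,3-diketone (hemiketal formation, loss of water) closes the pyranone of unit 1, and any benzyl ether lost here is harmless because all are removed in the next step.

**Step 13**
Reactants: 19 5-(benzyloxy)-2-(4-(benzyloxy)-3-{5,7-bis(benzyloxy)-2-[4-(benzyloxy)phenyl]-4-oxochromen-8-yl}phenyl)-7-methoxychromen-4-one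
Product: 20 sequoiaflavone
Conditions: H2 (1 atm), Pd/C, THF/MeOH, rt
Reagents that add atoms: none
Why: Hydrogenolysis of the five benzyl aryl ethers over palladium on carbon, which at low pressure should leave the methyl ether, the biaryl bond and both pyranone double bonds in place.

**Compound list**
1 | methyl 4-hydroxy-3-iodobenzoate | COC(=O)c1ccc(O)c(I)c1 | starting material
2 | methyl 4-(benzyloxy)-3-iodobenzoate | COC(=O)c1ccc(OCc2ccccc2)c(I)c1 | intermediate
3 | methyl 4-(benzyloxy)-3-(tributylstannyl)benzoate | CCCC[Sn](CCCC)(CCCC)c1cc(C(=O)OC)ccc1OCc1ccccc1 | intermediate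
4 | 3,5-bis(benzyloxy)phenol | Oc1cc(OCc2ccccc2)cc(OCc2ccccc2)c1 | starting material
5 | [2-(benzyloxy)-5-(methoxycarbonyl)phenyl]lead triacetate | COC(=O)c1ccc(OCc2ccccc2)c([Pb](OC(C)=O)(OC(C)=O)OC(C)=O)c1 | intermediate
6 | methyl 4-(benzyloxy)-3-[2,4-bis(benzyloxy)-6-hydroxyphenyl]benzoate | COC(=O)c1ccc(OCc2ccccc2)c(-c2c(O)cc(OCc3ccccc3)cc2OCc2ccccc2)c1 | intermediate
7 | 1-(benzyloxy)-4-ethynylbenzene | C#Cc1ccc(OCc2ccccc2)cc1 | starting material
8 | lithium [4-(benzyloxy)phenyl]acetylide | [Li]C#Cc1ccc(OCc2ccccc2)cc1 | intermediate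
9 | allyl 3-[4-(benzyloxy)phenyl]prop-2-ynoate | C=CCOC(=O)C#Cc1ccc(OCc2ccccc2)cc1 | intermediate
10 | allyl (Z)-3-{3,5-bis(benzyloxy)-2-[2-(benzyloxy)-5-(methoxycarbonyl)phenyl]phenoxy}-3-[4-(benzyloxy)phenyl]acrylate | C=CCOC(=O)/C=C(\Oc1cc(OCc2ccccc2)cc(OCc2ccccc2)c1-c1cc(C(=O)OC)ccc1OCc1ccccc1)c1ccc(OCc2ccccc2)cc1 | intermediate
11 | (Z)-3-{3,5-bis(benzyloxy)-2-[2-(benzyloxy)-5-(methoxycarbonyl)phenyl]phenoxy}-3-[4-(benzyloxy)phenyl]acrylic acid | OC(=O)/C=C(\Oc1cc(OCc2ccccc2)cc(OCc2ccccc2)c1-c1cc(C(=O)OC)ccc1OCc1ccccc1)c1ccc(OCc2ccccc2)cc1 | intermediate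
12 | (Z)-3-{3,5-bis(benzyloxy)-2-[2-(benzyloxy)-5-(methoxycarbonyl)phenyl]phenoxy}-3-[4-(benzyloxy)phenyl]acrylic trifluoroacetic anhydride | FC(F)(F)C(=O)OC(=O)/C=C(\Oc1cc(OCc2ccccc2)cc(OCc2ccccc2)c1-c1cc(C(=O)OC)ccc1OCc1ccccc1)c1ccc(OCc2ccccc2)cc1 | intermediate
13 | methyl 4-(benzyloxy)-3-{5,7-bis(benzyloxy)-2-[4-(benzyloxy)phenyl]-4-oxochromen-8-yl}benzoate | COC(=O)c1ccc(OCc2ccccc2)c(-c2c(OCc3ccccc3)cc(OCc3ccccc3)c3c(=O)cc(-c4ccc(OCc5ccccc5)cc4)oc23)c1 | intermediate
14 | 4-(benzyloxy)-3-{5,7-bis(benzyloxy)-2-[4-(benzyloxy)phenyl]-4-oxochromen-8-yl}benzoic acid | OC(=O)c1ccc(OCc2ccccc2)c(-c2c(OCc3ccccc3)cc(OCc3ccccc3)c3c(=O)cc(-c4ccc(OCc5ccccc5)cc4)oc23)c1 | intermediate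
15 | 2',6'-dihydroxy-4'-methoxyacetophenone | COc1cc(O)c(C(C)=O)c(O)c1 | starting material
16 | 2'-(benzyloxy)-6'-hydroxy-4'-methoxyacetophenone | COc1cc(O)c(C(C)=O)c(OCc2ccccc2)c1 | intermediate
17 | 2-acetyl-3-(benzyloxy)-5-methoxyphenyl 4-(benzyloxy)-3-{5,7-bis(benzyloxy)-2-[4-(benzyloxy)phenyl]-4-oxochromen-8-yl}benzoate | COc1cc(OC(=O)c2ccc(OCc3ccccc3)c(-c3c(OCc4ccccc4)cc(OCc4ccccc4)c4c(=O)cc(-c5ccc(OCc6ccccc6)cc5)oc34)c2)c(C(C)=O)c(OCc2ccccc2)c1 | intermediate
18 | 1-[2-(benzyloxy)-6-hydroxy-4-methoxyphenyl]-3-(4-(benzyloxy)-3-{5,7-bis(benzyloxy)-2-[4-(benzyloxy)phenyl]-4-oxochromen-8-yl}phenyl)propane-1,3-dione | COc1cc(O)c(C(=O)CC(=O)c2ccc(OCc3ccccc3)c(-c3c(OCc4ccccc4)cc(OCc4ccccc4)c4c(=O)cc(-c5ccc(OCc6ccccc6)cc5)oc34)c2)c(OCc2ccccc2)c1 | intermediate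
19 | 5-(benzyloxy)-2-(4-(benzyloxy)-3-{5,7-bis(benzyloxy)-2-[4-(benzyloxy)phenyl]-4-oxochromen-8-yl}phenyl)-7-methoxychromen-4-one | COc1cc(OCc2ccccc2)c2c(=O)cc(-c3ccc(OCc4ccccc4)c(-c4c(OCc5ccccc5)cc(OCc5ccccc5)c5c(=O)cc(-c6ccc(OCc7ccccc7)cc6)oc45)c3)oc2c1 | intermediate
20 | sequoiaflavone | COc1cc(O)c2c(=O)cc(-c3ccc(O)c(-c4c(O)cc(O)c5c(=O)cc(-c6ccc(O)cc6)oc45)c3)oc2c1 | target

**Step count.** Total: 13 steps. Longest linear sequence: 11 steps (1, 2, 3, 5, 6, 7, 8, 10, 11, 12, 13).

**Steps most likely to fail**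

Step 7. The acyl carbon of the mixed anhydride is deactivated by the β-oxygen, so ring closure may be slow. Intermolecular trifluoroacetylation of the electron-rich ring at the carbon between its two benzyloxy groups, acid-induced loss of benzyl groups, or cleavage of the enol ether could then compete. The fallback sets out from 6 and closes ring C through the O1–C2 bond instead. Chelation-controlled Fries-type ortho-acetylation (Ac2O, BF3·OEt2) should give methyl 3-[3-acetyl-4,6-bis(benzyloxy)-2-hydroxyphenyl]-4-(benzyloxy)benzoate F1. One-pot acylation of its lithium dianion (LiN(SiMe3)2, then 4-(benzyloxy)benzoyl chloride) should give the diketone methyl 4-(benzyloxy)-3-(4,6-bis(benzyloxy)-3-{3-[4-(benzyloxy)phenyl]-3-oxopropanoyl}-2-hydroxyphenyl)benzoate F2. Acid cyclodehydration (H2SO4 cat., AcOH) then returns to the route at 13.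

Step 3. The tin–lead exchange may be incomplete on the ester-bearing ring, leftover Pb(OAc)4 may oxidise the phenol, and a second arylation at the other ortho carbon may follow the first. The fallback replaces ligand coupling by cross-coupling. From 4, ortho-iodination (N-iodosuccinimide, CH2Cl2, low temperature, with chromatographic removal of any para isomer) gives 3,5-bis(benzyloxy)-2-iodophenol F3. From 2, Miyaura borylation (bis(pinacolato)diboron, Pd(dppf)Cl2, KOAc, dioxane) gives methyl 4-(benzyloxy)-3-(4,4,5,5-tetramethyl-1,3,2-dioxaborolan-2-yl)benzoate F4. Suzuki–Miyaura coupling of F3 with F4 (Pd(OAc)2, SPhos, K3PO4, toluene/H2O) returns to the route at 6.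

Step 5. Addition of the hindered phenoxide to the electron-rich arylpropiolate may be sluggish, and prolonged heating may erode the alkene geometry or reverse the addition. The fallback sets out from 9. Anti hydroiodination (NaI, AcOH, 70 °C) gives allyl (Z)-3-[4-(benzyloxy)phenyl]-3-iodoacrylate F5. Ullmann-type vinylation of phenol 6 with F5 (CuI, N,N-dimethylglycine, Cs2CO3, dioxane, 90 °C), which proceeds with retention of geometry, returns to the route at 10.

**Further compounds**
F1 | step 7 | methyl 3-[3-acetyl-4,6-bis(benzyloxy)-2-hydroxyphenyl]-4-(benzyloxy)benzoate | COC(=O)c1ccc(OCc2ccccc2)c(-c2c(O)c(C(C)=O)c(OCc3ccccc3)cc2OCc2ccccc2)c1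
F2 | step 7 | methyl 4-(benzyloxy)-3-(4,6-bis(benzyloxy)-3-{3-[4-(benzyloxy)phenyl]-3-oxopropanoyl}-2-hydroxyphenyl)benzoate | COC(=O)c1ccc(OCc2ccccc2)c(-c2c(O)c(C(=O)CC(=O)c3ccc(OCc4ccccc4)cc3)c(OCc3ccccc3)cc2OCc2ccccc2)c1
F3 | step 3 | 3,5-bis(benzyloxy)-2-iodophenol | Oc1cc(OCc2ccccc2)cc(OCc2ccccc2)c1I
F4 | step 3 | methyl 4-(benzyloxy)-3-(4,4,5,5-tetramethyl-1,3,2-dioxaborolan-2-yl)benzoate | COC(=O)c1ccc(OCc2ccccc2)c(B2OC(C)(C)C(C)(C)O2)c1
F5 | step 5 | allyl (Z)-3-[4-(benzyloxy)phenyl]-3-iodoacrylate | C=CCOC(=O)/C=C(\I)c1ccc(OCc2ccccc2)cc1
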